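The earlier runs and the new flask stem from a simulated flask with made-up constants; scatter was added.

Partner is conserved: each unit charged either becomes product or is lost. The flask held less partner (0.700 mM) than starting material (0.0010 M), so with partner the limiting reagent, I reckoned the flask by the share that gets captured.

| flask | starting material | partner | protic impurity | remark | time |
|---|---|---|---|---|---|
| larch | 0.0014 M | 0.70 mM (fed, over 20 s) | 0.020 mM | run made earlier |  |
| alder | 0.0022 M | 0.70 mM (fed, over 20 s) | 0.020 mM | run made earlier |  |
| birch | 0.0010 M | 1.4 mM (fed, over 20 s) | 0.020 mM | run made earlier |  |
| flask | 0.0010 M | 0.700 mM (fed, over 20 s) | 0.0200 mM |  | 2.5 min |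

- larch (time / s: starting material / %, product / %): 15.0: 72.4, 12.8; 40.0: 53.7, 40.1; 80.0: 51.6, 45.2; 120: 53.9, 44.8
- alder (time / s: starting material / %, product / %): 10.0: 87.2, 5.6; 20.0: 72.7, 14.6; 50.0: 69.7, 31.1; 120: 69.5, 30.9
- birch (time / s: starting material / %, product / %): 30.0: 13.3, 71.8; 60.0: 4.6, 90.9; 90.0: 4.3, 95.4; 120: 1.7, 96.6

(readings scatter by 1 percentage point)

- the numbers in the tables scatter by 1 percentage point (one standard deviation)
- a reading or a percentage of product counts all its forms, free or not
- the concentration of product that is asked is that of its free form alone

- concentration of starting material at 2.5 min, in M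
- concentration of product (only what is free in solution) at 2.5 min, in M

Over its last two readings larch turned 90.0% of its partner into product, and alder, richer in starting material, 97.4%. I therefore set the captured share to c/(c+D), with c the concentration of starting material and D the loss concentration, 0.119 mM: the c at which capture and loss run equal, read from larch with c as the mean of its first and last values. Birch's balance ended 0.0170 mM short, against 0.020 mM of impurity, so I let the impurity consume its charge of starting material.

I took two extreme versions of the flask. With c held at the charge, my rule gave 0.626 mM of product. With c held at the end value this leaves, 0.354 mM, it gave less, 0.524 mM. The real c runs between them. Using the mean gave 0.596 mM, and putting that back gave 0.597 mM of product and 0.383 mM of starting material. That was my reckoning. The forecast, calling the lost partner “consistent with the impurity destroying partner”, gave 3.300 × 10⁻⁴ M of starting material and 6.500 × 10⁻⁴ M of free product, a different pair.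

    starting material + protic impurity → quenched substrate (k = 560 M⁻¹ s⁻¹)
    partner → decomposed reagent (k = 0.0250 s⁻¹)
    starting material + partner → intermediate (k = 270 M⁻¹ s⁻¹)
    partner + product ⇌ idle adduct, settled at all times (K = 1900 M⁻¹)
    intermediate → product (k = 0.120 s⁻¹)

The flask held 3.70 × 10⁻⁴ M of starting material and 6.10 × 10⁻⁴ M of free product at 2.50 min. At 0.239 min, during the feed, partner in the flask went to the intermediate 7.3 times as fast as it decomposed, and decomposed reagent in the flask ended at 0.0901 mM. For the neighbour charged with 0.420 mM of partner, one round with D gave 0.366 mM, and that flask held 0.375 mM of free product.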